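## Retrosynthetic overview

1. Target ⇒ bis-angeloylation and desilylation of a 3,4-cis-diol; diol ⇒ dihydroxylation of a cycloheptene anti to O5; C11 ketone ⇒ cleavage of an exocyclic methylidene.
2. Seven-membered ring (formed last, step 11) ⇒ ring-closing metathesis of two vinyl groups held cis-1,3 on the cyclobutane; C5 carbinol ⇒ CBS reduction of the enone.
3. Neopentyl side chain ⇒ olefination and reductive methylation of a bridging cyclobutanone.
4. Cyclobutane and six-membered ring (formed first and together, step 6) ⇒ intramolecular crossed [2+2] of a vinylketene with a 1,3-diene, steered by one methyl stereocentre.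
5. Acyclic trienoic acid ⇒ Evans alkylation and two Wittig reactions.

Assumption: both ester groups are (Z)-2-methylbut-2-enoates (angelates), as the SMILES shows. Bicyclic compounds are numbered as bicyclo[3.1.1]heptane (C6 = carbonyl bridge, C7 = methyl/vinyl bridge, C2–C4 = three-carbon bridge). Tricyclic compounds are numbered as tricyclo[5.4.0.0(2,8)]undecane (C11 = ring ketone carbon, C6 = CMe2, C3–C5 = oxygenated carbons).

## Route

Step 1
Reactants: 1 (4S)-4-benzyl-3-propanoyl-1,3-oxazolidin-2-one; 2 ethyl (2E)-4-bromo-3-methylbut-2-enoate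
Product: 3 ethyl (2E,5R)-6-[(4S)-4-benzyl-2-oxo-1,3-oxazolidin-3-yl]-3,5-dimethyl-6-oxohex-2-enoate
Conditions: NaN(SiMe3)2, THF, −78 °C; then 2, −78 to −40 °C
Reagents that add atoms: none
Why: Evans asymmetric alkylation, in which the chelated Z-sodium enolate is alkylated by the allylic bromide on the face opposite the benzyl group, setting the (5R) methyl centre and bringing in the E-configured 3-methyl-enoate in one operation.

Step 2
Reactants: 3 alkylated imide
Product: 4 ethyl (2E,5R)-3,5-dimethyl-6-oxohex-2-enoate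
Conditions: Cp2Zr(H)Cl (1.6 equiv), THF, 20 °C; aqueous work-up
Reagents that add atoms: none
Why: Hydrozirconation of the imide carbonyl (amide-to-aldehyde reduction with Cp2Zr(H)Cl) gives a zirconium hemiaminal that releases the aldehyde and the auxiliary on work-up, while the less electrophilic conjugated ester and the trisubstituted alkene are left alone and the alpha-centre is not epimerised.

Step 3
Reactants: 4 aldehyde; 5 2-(triphenylphosphoranylidene)propanal
Product: 6 ethyl (2E,5R,6E)-3,5,7-trimethyl-8-oxoocta-2,6-dienoate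
Conditions: toluene, 90 °C
Reagents that add atoms: none
Why: Wittig olefination with a stabilised, non-basic formyl ylide gives the (E)-2-methyl-enal selectively without epimerising the neighbouring centre.

Step 4
Reactants: 6 enal
Product: 7 ethyl (2E,5R,6E)-3,5,7-trimethylnona-2,6,8-trienoate
Conditions: Ph3PCH3Br, KN(SiMe3)2, THF, 0 °C; then 6, −78 to 0 °C
Reagents that add atoms: methyltriphenylphosphonium bromide, C[P+](c1ccccc1)(c1ccccc1)c1ccccc1.[Br-]
Why: Wittig methylenation of the aldehyde is far faster than attack on the hindered conjugated ester and completes the (E)-1,3-diene that later acts as ketenophile.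

Step 5
Reactants: 7 triene ester
Product: 8 (2E,5R,6E)-3,5,7-trimethylnona-2,6,8-trienoic acid
Conditions: LiOH, THF/MeOH/H2O, 45 °C; then 1 M HCl to pH 3, 0 °C
Reagents that add atoms: lithium hydroxide, [Li+].[OH-]
Why: Saponification of the ester, with no stereocentre alpha to a carbonyl that could epimerise.

Step 6
Reactants: 8 trienoic acid
Product: 11 (1S,4R,5R,7R)-7-ethenyl-4,7-dimethyl-2-methylidenebicyclo[3.1.1]heptan-6-one, via acid chloride 9 (not isolated), via vinylketene 10 (not isolated)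
Conditions: (COCl)2, cat. DMF, CH2Cl2, 0 to 20 °C; evaporate; then slow addition (8 h) to Et3N (3 equiv), toluene, 110 °C, final 0.005 M
Reagents that add atoms: none
Why: Intramolecular crossed [2+2] cycloaddition of a vinylketene with an alkene (the geranoyl chloride to 2-methylidenebicyclo[3.1.1]heptan-6-one reaction type), in which gamma-deprotonation of the methyl cis to the acyl group gives the vinylketene, its carbonyl carbon bonds to the diene CH and its alpha-carbon to the allyl-stabilised C(Me)(vinyl) terminus so that cyclobutanone and six-membered ring close together, the addition is suprafacial on the E-alkene (C7 methyl syn and vinyl anti to the three-carbon bridge), and the allylic methyl centre, which keeps its methyl away from the cis-methyl of the alkene to avoid allylic 1,3-strain, lets the tethered ketene reach only one alkene face so that the 4-methyl ends on the carbonyl-bridge side and C1, C5 and C7 are fixed.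

Step 7
Reactants: 11 bicyclic ketone; 12 triethyl 2-phosphonopropanoate
Product: 13 ethyl 2-[7-ethenyl-4,7-dimethyl-2-methylidenebicyclo[3.1.1]heptan-6-ylidene]propanoate (cage as in 11; both alkene isomers)
Conditions: NaH, DME, 0 °C; then 11, 85 °C
Reagents that add atoms: none
Why: Horner–Wadsworth–Emmons olefination driven by release of cyclobutanone strain, with both alkene isomers carried on because the geometry is erased in the next step.

Step 8
Reactants: 13 alkylidene ester
Product: 15 ethyl 2-[(1S,4R,5S,6S,7R)-7-ethenyl-4,7-dimethyl-2-methylidenebicyclo[3.1.1]heptan-6-yl]-2-methylpropanoate, via lithium enolate 14 (not isolated)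
Conditions: Li (2.2 equiv), NH3/THF, t-BuOH (1.0 equiv), −78 °C; then MeI (5 equiv), −78 to −33 °C
Reagents that add atoms: iodomethane, CI
Why: Dissolving-metal reductive alkylation of an alpha,beta-unsaturated ester (Stork type), in which the beta-carbanion on the cyclobutane pyramidalises with the bulky ester-bearing carbon anti to the three-carbon bridge (away from the 4-methyl and the bridge CH2) and is protonated on its outward lobe, giving C6–H syn to the bridge and the side chain cis to the C7 vinyl group, after which the ester enolate is C-methylated to the quaternary carbon while the isolated alkenes stay inert.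

Step 9
Reactants: 15 gem-dimethyl ester
Product: 16 2-[(1S,4R,5S,6S,7R)-7-ethenyl-4,7-dimethyl-2-methylidenebicyclo[3.1.1]heptan-6-yl]-N-methoxy-N,2-dimethylpropanamide
Conditions: MeNH(OMe)·HCl (4 equiv), AlMe3 (4 equiv), CH2Cl2, 0 °C; then 15, toluene, 80 °C
Reagents that add atoms: N,O-dimethylhydroxylamine hydrochloride, CNOC.Cl
Why: Weinreb aminolysis of a hindered ester with the aluminium amide, which prepares the neopentyl acyl group for a single addition of an organometallic.

Step 10
Reactants: 16 Weinreb amide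
Product: 17 4-[(1S,4R,5S,6S,7R)-7-ethenyl-4,7-dimethyl-2-methylidenebicyclo[3.1.1]heptan-6-yl]-4-methylpent-1-en-3-one
Conditions: CH2=CHMgBr (3 equiv), THF, 0 to 40 °C; inverse quench into cold 1 M HCl
Reagents that add atoms: vinylmagnesium bromide, C=C[Mg]Br
Why: Weinreb ketone synthesis, in which the magnesium chelate survives until the acidic quench that also protonates the released amine so it cannot add to the vinyl ketone.

Step 11
Reactants: 17 vinyl ketone
Product: 18 (1S,2R,7S,8S,9R)-2,6,6,9-tetramethyl-11-methylidenetricyclo[5.4.0.0(2,8)]undec-3-en-5-one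
Conditions: second-generation Grubbs catalyst RuCl2(=CHPh)(PCy3)(H2IMes) (5 mol%), CH2Cl2, 40 °C, 0.005 M
Reagents that add atoms: none
Why: Ring-closing metathesis of the two vinyl groups, which the cyclobutane holds cis-1,3 and close together, closes the seven-membered ring as a cis-enone, and the distant 1,1-disubstituted exocyclic alkene cannot reach either partner.

Step 12
Reactants: 18 tricyclic enone
Product: 19 (1S,2R,5R,7S,8S,9R)-2,6,6,9-tetramethyl-11-methylidenetricyclo[5.4.0.0(2,8)]undec-3-en-5-ol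
Conditions: (S)-2-methyl-CBS-oxazaborolidine (0.2 equiv), catecholborane (1.5 equiv), toluene, −78 °C
Reagents that add atoms: none
Why: Corey–Bakshi–Shibata reduction under reagent control (needed because the cage is nearly mirror-symmetric around the enone), in which the quaternary C6 acts as the large and the vinylic CH as the small group so the (S)-catalyst gives the (5R)-alcohol, and catecholborane at −78 °C does not hydroborate the exocyclic alkene.

Step 13
Reactants: 19 allylic alcohol
Product: 20 (1S,2R,5R,7S,8S,9R)-5-[(tert-butyldimethylsilyl)oxy]-2,6,6,9-tetramethyl-11-methylidenetricyclo[5.4.0.0(2,8)]undec-3-ene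
Conditions: TBSOTf, 2,6-lutidine, CH2Cl2, −78 to 0 °C
Reagents that add atoms: tert-butyldimethylsilyl trifluoromethanesulfonate, CC(C)(C)[Si](C)(C)OS(=O)(=O)C(F)(F)F
Why: Silylation of the hindered neopentyl alcohol with the silyl triflate gives a bulky ether that later steers the dihydroxylation and keeps O5 out of the acylation.

Step 14
Reactants: 20 silyl ether
Product: 22 (1R,2R,5R,7S,8S,9R)-5-[(tert-butyldimethylsilyl)oxy]-2,6,6,9-tetramethyltricyclo[5.4.0.0(2,8)]undec-3-en-11-one, via diol 21 (not isolated)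
Conditions: OsO4 (2 mol%), NaIO4 (2.1 equiv), 2,6-lutidine, dioxane/H2O 3:1, 0 to 20 °C, stopped when 20 is consumed
Reagents that add atoms: osmium tetroxide, O=[Os](=O)(=O)=O; sodium periodate, [Na+].[O-]I(=O)(=O)=O
Why: Lemieux–Johnson oxidative cleavage, in which the open 1,1-disubstituted exocyclic alkene is osmylated (from the face away from the C2 methyl) faster than the ring alkene, which is cis-disubstituted, flanked by a quaternary carbon and deactivated by the allylic silyloxy group, so only the methylidene is cut to the C11 ketone.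

Step 15
Reactants: 22 enone-free ring alkene ketone
Product: 23 (1R,2R,3S,4S,5S,7S,8S,9R)-5-[(tert-butyldimethylsilyl)oxy]-3,4-dihydroxy-2,6,6,9-tetramethyltricyclo[5.4.0.0(2,8)]undecan-11-one
Conditions: OsO4 (5 mol%), 4-methylmorpholine N-oxide (2 equiv), acetone/H2O 5:1, 20 °C
Reagents that add atoms: osmium tetroxide, O=[Os](=O)(=O)=O; 4-methylmorpholine N-oxide, C[N+]1([O-])CCOCC1; water, O
Why: Upjohn syn-dihydroxylation, in which by the Kishi rule OsO4 adds to the cycloheptene face opposite the allylic silyloxy group and so gives the 3,4-cis-diol trans to O5.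

Step 16
Reactants: 23 diol; 24 angelic acid, (2Z)-2-methylbut-2-enoic acid
Product: 26 (1R,2R,3S,4S,5S,7S,8S,9R)-5-[(tert-butyldimethylsilyl)oxy]-2,6,6,9-tetramethyl-11-oxotricyclo[5.4.0.0(2,8)]undecane-3,4-diyl bis[(2Z)-2-methylbut-2-enoate], via mixed anhydride 25 (not isolated)
Conditions: 24 (6 equiv), 2,4,6-trichlorobenzoyl chloride (6 equiv), Et3N (12 equiv), toluene, 20 °C, 2 h; then 23, 80 °C, 24 h
Reagents that add atoms: none
Why: Yamaguchi-type esterification through the mixed anhydride of angelic acid, run without a nucleophilic catalyst so the Z-alkene does not isomerise to the tiglate, acylates both secondary hydroxyls while O5 stays silylated.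

Step 17
Reactants: 26 silylated bis-angelate
Product: 27 (1R,2R,3S,4R,5S,7S,8S,9R)-5-hydroxy-2,6,6,9-tetramethyl-11-oxotricyclo[5.4.0.0(2,8)]undecane-3,4-diyl bis[(2Z)-2-methylbut-2-enoate] (CNP0344448.1)
Conditions: HF·pyridine, THF/pyridine, 0 to 20 °C
Reagents that add atoms: none
Why: Fluoride-mediated desilylation under mildly acidic conditions frees O5 without moving an acyl group or isomerising the angelates.

## Compound list

1 | (4S)-4-benzyl-3-propanoyl-1,3-oxazolidin-2-one | CCC(=O)N1[C@@H](Cc2ccccc2)COC1=O | starting material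
2 | ethyl (2E)-4-bromo-3-methylbut-2-enoate | CCOC(=O)/C=C(\C)CBr | starting material
3 | ethyl (2E,5R)-6-[(4S)-4-benzyl-2-oxo-1,3-oxazolidin-3-yl]-3,5-dimethyl-6-oxohex-2-enoate | CCOC(=O)/C=C(\C)C[C@@H](C)C(=O)N1[C@@H](Cc2ccccc2)COC1=O | intermediate
4 | ethyl (2E,5R)-3,5-dimethyl-6-oxohex-2-enoate | CCOC(=O)/C=C(\C)C[C@@H](C)C=O | intermediate
5 | 2-(triphenylphosphoranylidene)propanal | CC(C=O)=P(c1ccccc1)(c1ccccc1)c1ccccc1 | starting material
6 | ethyl (2E,5R,6E)-3,5,7-trimethyl-8-oxoocta-2,6-dienoate | CCOC(=O)/C=C(\C)C[C@@H](C)/C=C(\C)C=O | intermediate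
7 | ethyl (2E,5R,6E)-3,5,7-trimethylnona-2,6,8-trienoate | CCOC(=O)/C=C(\C)C[C@@H](C)/C=C(\C)C=C | intermediate
8 | (2E,5R,6E)-3,5,7-trimethylnona-2,6,8-trienoic acid | OC(=O)/C=C(\C)C[C@@H](C)/C=C(\C)C=C | intermediate
9 | (2E,5R,6E)-3,5,7-trimethylnona-2,6,8-trienoyl chloride | ClC(=O)/C=C(\C)C[C@@H](C)/C=C(\C)C=C | intermediate
10 | (5R,6E)-5,7-dimethyl-3-methylidenenona-1,6,8-trien-1-one (vinylketene) | O=C=CC(=C)C[C@@H](C)/C=C(\C)C=C | intermediate
11 | (1S,4R,5R,7R)-7-ethenyl-4,7-dimethyl-2-methylidenebicyclo[3.1.1]heptan-6-one | O=C1[C@@H]2[C@H](C)CC(=C)[C@H]1[C@]2(C)C=C | intermediate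
12 | triethyl 2-phosphonopropanoate | CCOC(=O)C(C)P(=O)(OCC)OCC | starting material
13 | ethyl 2-[7-ethenyl-4,7-dimethyl-2-methylidenebicyclo[3.1.1]heptan-6-ylidene]propanoate (cage as in 11; both alkene isomers) | CCOC(=O)C(C)=C1[C@@H]2[C@H](C)CC(=C)[C@H]1[C@]2(C)C=C | intermediate
14 | lithium enolate of 15 (lithium 1-ethoxy-2-[bicyclic-6-yl]prop-1-en-1-olate; C6–H syn to the C2–C4 bridge) | CCOC([O-])=C(C)[C@H]1[C@@H]2[C@H](C)CC(=C)[C@H]1[C@]2(C)C=C.[Li+] | intermediate
15 | ethyl 2-[(1S,4R,5S,6S,7R)-7-ethenyl-4,7-dimethyl-2-methylidenebicyclo[3.1.1]heptan-6-yl]-2-methylpropanoate | CCOC(=O)C(C)(C)[C@H]1[C@@H]2[C@H](C)CC(=C)[C@H]1[C@]2(C)C=C | intermediate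
16 | 2-[(1S,4R,5S,6S,7R)-7-ethenyl-4,7-dimethyl-2-methylidenebicyclo[3.1.1]heptan-6-yl]-N-methoxy-N,2-dimethylpropanamide | CON(C)C(=O)C(C)(C)[C@H]1[C@@H]2[C@H](C)CC(=C)[C@H]1[C@]2(C)C=C | intermediate
17 | 4-[(1S,4R,5S,6S,7R)-7-ethenyl-4,7-dimethyl-2-methylidenebicyclo[3.1.1]heptan-6-yl]-4-methylpent-1-en-3-one | C=CC(=O)C(C)(C)[C@H]1[C@@H]2[C@H](C)CC(=C)[C@H]1[C@]2(C)C=C | intermediate
18 | (1S,2R,7S,8S,9R)-2,6,6,9-tetramethyl-11-methylidenetricyclo[5.4.0.0(2,8)]undec-3-en-5-one | O=C1C(C)(C)[C@H]2[C@@H]3[C@H](C)CC(=C)[C@H]2[C@]3(C)C=C1 | intermediate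
19 | (1S,2R,5R,7S,8S,9R)-2,6,6,9-tetramethyl-11-methylidenetricyclo[5.4.0.0(2,8)]undec-3-en-5-ol | O[C@H]1C(C)(C)[C@H]2[C@@H]3[C@H](C)CC(=C)[C@H]2[C@]3(C)C=C1 | intermediate
20 | (1S,2R,5R,7S,8S,9R)-5-[(tert-butyldimethylsilyl)oxy]-2,6,6,9-tetramethyl-11-methylidenetricyclo[5.4.0.0(2,8)]undec-3-ene | CC(C)(C)[Si](C)(C)O[C@H]1C(C)(C)[C@H]2[C@@H]3[C@H](C)CC(=C)[C@H]2[C@]3(C)C=C1 | intermediate
21 | 5-[(tert-butyldimethylsilyl)oxy]-11-(hydroxymethyl)-2,6,6,9-tetramethyltricyclo[5.4.0.0(2,8)]undec-3-en-11-ol (other centres as in 20; C11 hydroxyl anti to the C2 methyl) | CC(C)(C)[Si](C)(C)O[C@H]1C(C)(C)[C@H]2[C@@H]3[C@H](C)C[C@@](O)(CO)[C@H]2[C@]3(C)C=C1 | intermediate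
22 | (1R,2R,5R,7S,8S,9R)-5-[(tert-butyldimethylsilyl)oxy]-2,6,6,9-tetramethyltricyclo[5.4.0.0(2,8)]undec-3-en-11-one | CC(C)(C)[Si](C)(C)O[C@H]1C(C)(C)[C@H]2[C@@H]3[C@H](C)CC(=O)[C@H]2[C@]3(C)C=C1 | intermediate
23 | (1R,2R,3S,4S,5S,7S,8S,9R)-5-[(tert-butyldimethylsilyl)oxy]-3,4-dihydroxy-2,6,6,9-tetramethyltricyclo[5.4.0.0(2,8)]undecan-11-one | O[C@@H]1[C@@H](O[Si](C)(C)C(C)(C)C)C(C)(C)[C@H]2[C@@H]3[C@H](C)CC(=O)[C@H]2[C@]3(C)[C@@H]1O | intermediate
24 | angelic acid, (2Z)-2-methylbut-2-enoic acid | C/C=C(/C)C(=O)O | starting material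
25 | (2Z)-2-methylbut-2-enoic 2,4,6-trichlorobenzoic anhydride | C/C=C(/C)C(=O)OC(=O)c1c(Cl)cc(Cl)cc1Cl | intermediate
26 | (1R,2R,3S,4S,5S,7S,8S,9R)-5-[(tert-butyldimethylsilyl)oxy]-2,6,6,9-tetramethyl-11-oxotricyclo[5.4.0.0(2,8)]undecane-3,4-diyl bis[(2Z)-2-methylbut-2-enoate] | C/C=C(/C)C(=O)O[C@@H]1[C@@H](O[Si](C)(C)C(C)(C)C)C(C)(C)[C@H]2[C@@H]3[C@H](C)CC(=O)[C@H]2[C@]3(C)[C@@H]1OC(=O)/C(C)=C\C | intermediate
27 | (1R,2R,3S,4R,5S,7S,8S,9R)-5-hydroxy-2,6,6,9-tetramethyl-11-oxotricyclo[5.4.0.0(2,8)]undecane-3,4-diyl bis[(2Z)-2-methylbut-2-enoate] | C/C=C(/C)C(=O)O[C@@H]1[C@@H](O)C(C)(C)[C@H]2[C@@H]3[C@H](C)CC(=O)[C@H]2[C@]3(C)[C@@H]1OC(=O)/C(C)=C\C | target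

## Step count and weak points

Total step count: 17. Longest linear sequence: 17 (the route is fully linear from 1).

The three steps most likely to fail are 6, 7 and 8.

Step 6 can give the endocyclic isomer through deprotonation at the chain CH2, ketene oligomers, or scrambled C7 geometry if the diene makes the addition stepwise. The fallback replaces the ketene by a keteniminium ion and sets out from 8. Amidation (pivaloyl chloride, Et3N, then pyrrolidine) gives 1-[(2E,5R,6E)-3,5,7-trimethylnona-2,6,8-trienoyl]pyrrolidine F1. Tf2O and 2,4,6-collidine in 1,2-dichloroethane (0 to 80 °C) convert F1, by gamma-deprotonation of the O-triflyl iminium ion, into a vinylketeniminium ion. This ion undergoes the same crossed [2+2] at lower temperature and cannot dimerise, giving 1-[(1S,4R,5R,7R)-7-ethenyl-4,7-dimethyl-2-methylidenebicyclo[3.1.1]heptan-6-ylidene]pyrrolidin-1-ium trifluoromethanesulfonate F2. Aqueous NaHCO3 hydrolysis brings the route back at 11.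

Step 7 may stall because the cyclobutanone is shielded on one face by the three-carbon bridge and on the other by the axial vinyl group, and the phosphonate carbanion is tertiary. The fallback uses a small linear nucleophile and a rearrangement instead of an olefination, and sets out from 11. LiC≡COEt (THF, −78 °C) adds anti to the bridge to give 6-(ethoxyethynyl)-7-ethenyl-4,7-dimethyl-2-methylidenebicyclo[3.1.1]heptan-6-ol F3. Meyer–Schuster rearrangement (cat. H2SO4, wet THF) gives ethyl 2-[7-ethenyl-4,7-dimethyl-2-methylidenebicyclo[3.1.1]heptan-6-ylidene]acetate F4. Li/NH3 then MeI, as in step 8, gives ethyl 2-[7-ethenyl-4,7-dimethyl-2-methylidenebicyclo[3.1.1]heptan-6-yl]propanoate F5. A second methylation (LiN(iPr)2, then MeI, THF, −78 °C) comes back to the route at 15.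

Step 8 carries the least certain stereocentre: protonation could occur on the other lobe and place the side chain syn to the bridge, and the ester could be over-reduced. The fallback delivers the quaternary carbon as a nucleophile to the only open face and then removes the oxygen; it sets out from 11. Reformatsky addition (ethyl 2-bromo-2-methylpropanoate, Zn, THF, 65 °C) anti to the bridge gives ethyl 2-[7-ethenyl-6-hydroxy-4,7-dimethyl-2-methylidenebicyclo[3.1.1]heptan-6-yl]-2-methylpropanoate F6, with the side chain already cis to the vinyl group. Oxalyl chloride and then aqueous CsOH give caesium 2-{[6-(1-ethoxy-2-methyl-1-oxopropan-2-yl)-7-ethenyl-4,7-dimethyl-2-methylidenebicyclo[3.1.1]heptan-6-yl]oxy}-2-oxoacetate F7. Photoredox deoxygenation ([Ir(dF(CF3)ppy)2(dtbbpy)]PF6, blue light, 2,4,6-triisopropylbenzenethiol as hydrogen-atom donor, wet DME) forms the tertiary cyclobutyl radical, which takes up hydrogen on its outward lobe and comes back to the route at 15.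

Further compounds
F1 | step 6 | 1-[(2E,5R,6E)-3,5,7-trimethylnona-2,6,8-trienoyl]pyrrolidine | O=C(/C=C(\C)C[C@@H](C)/C=C(\C)C=C)N1CCCC1
F2 | step 6 | 1-[(1S,4R,5R,7R)-7-ethenyl-4,7-dimethyl-2-methylidenebicyclo[3.1.1]heptan-6-ylidene]pyrrolidin-1-ium trifluoromethanesulfonate | [N+]1(CCCC1)=C2[C@@H]3[C@H](C)CC(=C)[C@H]2[C@]3(C)C=C.[O-]S(=O)(=O)C(F)(F)F
F3 | step 7 | 6-(ethoxyethynyl)-7-ethenyl-4,7-dimethyl-2-methylidenebicyclo[3.1.1]heptan-6-ol (cage as in 11; alkynyl anti to the C2–C4 bridge) | CCOC#C[C@@]1(O)[C@@H]2[C@H](C)CC(=C)[C@H]1[C@]2(C)C=C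
F4 | step 7 | ethyl 2-[7-ethenyl-4,7-dimethyl-2-methylidenebicyclo[3.1.1]heptan-6-ylidene]acetate (cage as in 11) | CCOC(=O)C=C1[C@@H]2[C@H](C)CC(=C)[C@H]1[C@]2(C)C=C
F5 | step 7 | ethyl 2-[7-ethenyl-4,7-dimethyl-2-methylidenebicyclo[3.1.1]heptan-6-yl]propanoate (ring centres as in 15; both epimers at the propanoate carbon) | CCOC(=O)C(C)[C@H]1[C@@H]2[C@H](C)CC(=C)[C@H]1[C@]2(C)C=C
F6 | step 8 | ethyl 2-[7-ethenyl-6-hydroxy-4,7-dimethyl-2-methylidenebicyclo[3.1.1]heptan-6-yl]-2-methylpropanoate (cage as in 11; side chain anti to the C2–C4 bridge) | CCOC(=O)C(C)(C)[C@@]1(O)[C@@H]2[C@H](C)CC(=C)[C@H]1[C@]2(C)C=C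
F7 | step 8 | caesium 2-{[6-(1-ethoxy-2-methyl-1-oxopropan-2-yl)-7-ethenyl-4,7-dimethyl-2-methylidenebicyclo[3.1.1]heptan-6-yl]oxy}-2-oxoacetate | CCOC(=O)C(C)(C)[C@@]1(OC(=O)C(=O)[O-])[C@@H]2[C@H](C)CC(=C)[C@H]1[C@]2(C)C=C.[Cs+]
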